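**Plan**

1. The heptane chain is numbered from the trioxygenated ring (C1) to the 4-hydroxyphenyl ring (C7). C1 is benzylic and sits 1,5 to the oxygen on C5, so C1–C5 and O-5 can be held as a temporary oxane (tetrahydropyran) ring whose benzylic C1–O bond is cleaved by hydrogenolysis at the end.
2. Retrosynthesis: re-form C1–O-5 (target ⇒ 2-aryl-6-arylethyl-oxan-4-ol), invert C3, then cut C4–C5, C5–O and C3–O together (three-component Prins: homoallylic alcohol + aldehyde + trifluoroacetate), then cut C1–C2 (allylation of an aryl aldehyde).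
3. Forward: aryl aldehyde + allyl unit (C2–C4) gives the benzylic homoallylic alcohol; the Prins closure joins C4 to C5 and builds the oxane; C3 is inverted; hydrolysis and hydrogenolysis open the ring and free the phenols.
4. Stereochemistry: C1 comes from Brown allylboration. C5 and C3 are relayed from C1 in the chair Prins transition state (all-cis). A ring-cis O-3/C5 relation corresponds to an anti-diol, so C3 is inverted (Mitsunobu) to the 2,4-trans oxane that maps onto the syn-(3R,5S)-diol. C1 is then erased.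
5. Helpers: two tosylates make the C1 aryl ring electron-poor for the Prins step; a benzyl ether masks the other phenol; all are removed in steps 7 and 8.

Key step: step 5

Remark: 5-hydroxyvanillin, 3-(4-hydroxyphenyl)propan-1-ol and the (+)-α-pinene-derived allylborane solution are taken as commercial; Ts = 4-methylbenzenesulfonyl.

**Route**

Step 1
Reactants: 1 3,4-dihydroxy-5-methoxybenzaldehyde (5-hydroxyvanillin)
Product: 2 3-methoxy-4,5-bis(tosyloxy)benzaldehyde
Conditions: TsCl (2.4 equiv), Et3N, DMAP (cat.), CH2Cl2, 0 °C → rt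
Reagents that add atoms: 4-toluenesulfonyl chloride (TsCl), Cc1ccc(S(=O)(=O)Cl)cc1
Why: DMAP-catalysed O-sulfonylation of both phenols should be clean, and the two sulfonates turn the ring from a donor into an acceptor, which step 5 needs to suppress benzylic ionisation at C1.

Step 2
Reactants: 2 3-methoxy-4,5-bis(tosyloxy)benzaldehyde; 3 (−)-B-allyldiisopinocampheylborane [(−)-Ipc2B(allyl), from (+)-α-pinene]
Product: 5 (S)-1-[3-methoxy-4,5-bis(tosyloxy)phenyl]but-3-en-1-ol, via diisopinocampheylborinate ester 4 (not isolated)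
Conditions: Et2O, −78 °C; then NaOH, H2O2, 0 °C → rt
Reagents that add atoms: (−)-B-allyldiisopinocampheylborane 3, C=CCB([C@@H]1C[C@@H]2C[C@H]([C@H]1C)C2(C)C)[C@@H]1C[C@@H]2C[C@H]([C@H]1C)C2(C)C
Why: Brown asymmetric allylboration through a closed chair transition state should deliver allyl to the Si face of the aryl aldehyde with this reagent antipode and so set C1 as S; aryl sulfonates are inert to the borane and to the brief oxidative work-up.

Step 3
Reactants: 6 3-(4-hydroxyphenyl)propan-1-ol
Product: 7 3-[4-(benzyloxy)phenyl]propan-1-ol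
Conditions: BnBr, K2CO3, acetone, reflux
Reagents that add atoms: benzyl bromide, BrCc1ccccc1
Why: Williamson etherification should be selective for the phenol, since carbonate deprotonates only the phenolic OH and the aliphatic alcohol stays un-ionised.

Step 4
Reactants: 7 3-[4-(benzyloxy)phenyl]propan-1-ol
Product: 8 3-[4-(benzyloxy)phenyl]propanal
Conditions: TEMPO (cat.), PhI(OAc)2, CH2Cl2, rt
Reagents that add atoms: none
Why: Oxoammonium-mediated (TEMPO/BAIB) oxidation of a primary alcohol should stop at the aldehyde in the absence of water and leave the aryl benzyl ether untouched.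

Step 5
Reactants: 5 (S)-1-[3-methoxy-4,5-bis(tosyloxy)phenyl]but-3-en-1-ol; 8 3-[4-(benzyloxy)phenyl]propanal
Product: 11 (2S,4R,6S)-2-{2-[4-(benzyloxy)phenyl]ethyl}-6-[3-methoxy-4,5-bis(tosyloxy)phenyl]oxan-4-ol, via (E)-oxocarbenium ion 9 (not isolated), via oxan-4-yl trifluoroacetate 10 (not isolated)
Conditions: TFA, CH2Cl2, 0 °C → rt; then K2CO3 (cat.), MeOH, 0 °C
Reagents that add atoms: trifluoroacetic acid, OC(=O)C(F)(F)F (supplies the oxygen on C3)
Why: Acid-promoted condensation of 5 with 8 should give the (E)-oxocarbenium ion 9, whose terminal alkene carbon (C4) attacks the oxocarbenium carbon (C5) through a chair transition state, and the oxan-4-yl cation so formed is trapped by trifluoroacetate, so that alcohol, aldehyde and oxygen nucleophile are joined in one operation with formation of the C4–C5, C5–O and C3–O bonds. The closest known reaction type is the Prins cyclisation of 1-arylbut-3-en-1-ols with aldehydes in TFA followed by methanolysis of the trifluoroacetate. The oxane ring closes in a 6-endo-trig cation–olefin mode. C5 is controlled by the C1 stereocentre because the aryl group and the arylethyl chain both take equatorial positions on the chair with an E oxocarbenium ion (2,6-cis), and C3 is controlled by equatorial capture of the ring cation (all-cis, 4R), the epimer that step 6 inverts. The step needs cyclisation to outrun 2-oxonia-Cope side-chain exchange and benzylic ionisation at C1, which would erode enantiopurity; the two sulfonate groups, para and meta to C1, make the aryl ring a poor cation stabiliser and should secure this.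

Step 6
Reactants: 11 (2S,4R,6S)-2-{2-[4-(benzyloxy)phenyl]ethyl}-6-[3-methoxy-4,5-bis(tosyloxy)phenyl]oxan-4-ol
Product: 12 (2S,4S,6S)-2-{2-[4-(benzyloxy)phenyl]ethyl}-6-[3-methoxy-4,5-bis(tosyloxy)phenyl]oxan-4-yl 4-nitrobenzoate
Conditions: 4-nitrobenzoic acid, PPh3, DIAD, THF, 0 °C → rt
Reagents that add atoms: 4-nitrobenzoic acid, O=C(O)c1ccc([N+](=O)[O-])cc1
Why: Mitsunobu reaction on the unhindered equatorial alcohol should proceed by SN2 displacement of the alkoxyphosphonium ion with clean inversion at C3, giving the axial ester whose 2,4-trans relation is that of the syn-1,3-diol.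

Step 7
Reactants: 12 (2S,4S,6S)-2-{2-[4-(benzyloxy)phenyl]ethyl}-6-[3-methoxy-4,5-bis(tosyloxy)phenyl]oxan-4-yl 4-nitrobenzoate
Product: 13 (2S,4S,6S)-2-{2-[4-(benzyloxy)phenyl]ethyl}-6-(3,4-dihydroxy-5-methoxyphenyl)oxan-4-ol
Conditions: KOH, 1,4-dioxane–H2O (degassed, Ar), reflux; then aq. HCl
Reagents that add atoms: none
Why: Saponification of the ester and hydroxide attack at sulfur of both aryl sulfonates (aryloxide leaving groups) should free the three hydroxyls in one operation; an alcohol-free medium avoids alkyl tosylate formation and phenol O-alkylation, and any epimerisation at C1 through a quinone methide is harmless because C1 is erased in step 8.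

Step 8
Reactants: 13 (2S,4S,6S)-2-{2-[4-(benzyloxy)phenyl]ethyl}-6-(3,4-dihydroxy-5-methoxyphenyl)oxan-4-ol
Product: 14 (3R,5S)-1-(3,4-dihydroxy-5-methoxyphenyl)-7-(4-hydroxyphenyl)heptane-3,5-diol (target)
Conditions: H2 (1–3 atm), Pd(OH)2/C, MeOH, HCl (cat.), rt
Reagents that add atoms: none
Why: Catalytic hydrogenolysis should cleave the aryl benzyl ether and the benzylic C1–O bond of the 2-aryl oxane (a cyclic benzylic ether activated by the now electron-rich 4-hydroxyaryl ring and trace acid), turning C1 into CH2 and releasing the C5 hydroxyl, while the non-benzylic C3 and C5 centres are untouched.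

**Compound list**

1 | 3,4-dihydroxy-5-methoxybenzaldehyde (5-hydroxyvanillin) | COc1cc(C=O)cc(O)c1O | starting material
2 | 3-methoxy-4,5-bis(tosyloxy)benzaldehyde | COc1cc(C=O)cc(OS(=O)(=O)c2ccc(C)cc2)c1OS(=O)(=O)c1ccc(C)cc1 | intermediate
3 | (−)-B-allyldiisopinocampheylborane | C=CCB([C@@H]1C[C@@H]2C[C@H]([C@H]1C)C2(C)C)[C@@H]1C[C@@H]2C[C@H]([C@H]1C)C2(C)C | starting material
4 | (S)-1-[3-methoxy-4,5-bis(tosyloxy)phenyl]but-3-en-1-yl diisopinocampheylborinate | COc1cc([C@@H](OB([C@@H]2C[C@@H]3C[C@H]([C@H]2C)C3(C)C)[C@@H]2C[C@@H]3C[C@H]([C@H]2C)C3(C)C)CC=C)cc(OS(=O)(=O)c2ccc(C)cc2)c1OS(=O)(=O)c1ccc(C)cc1 | intermediate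
5 | (S)-1-[3-methoxy-4,5-bis(tosyloxy)phenyl]but-3-en-1-ol | COc1cc([C@@H](O)CC=C)cc(OS(=O)(=O)c2ccc(C)cc2)c1OS(=O)(=O)c1ccc(C)cc1 | intermediate
6 | 3-(4-hydroxyphenyl)propan-1-ol | OCCCc1ccc(O)cc1 | starting material
7 | 3-[4-(benzyloxy)phenyl]propan-1-ol | OCCCc1ccc(OCc2ccccc2)cc1 | intermediate
8 | 3-[4-(benzyloxy)phenyl]propanal | O=CCCc1ccc(OCc2ccccc2)cc1 | intermediate
9 | (E)-oxocarbenium trifluoroacetate from 5 and 8 | COc1cc([C@@H](/[O+]=C/CCc2ccc(OCc3ccccc3)cc2)CC=C)cc(OS(=O)(=O)c2ccc(C)cc2)c1OS(=O)(=O)c1ccc(C)cc1.[O-]C(=O)C(F)(F)F | intermediate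
10 | (2S,4R,6S)-2-{2-[4-(benzyloxy)phenyl]ethyl}-6-[3-methoxy-4,5-bis(tosyloxy)phenyl]oxan-4-yl trifluoroacetate | COc1cc([C@@H]2C[C@H](OC(=O)C(F)(F)F)C[C@H](CCc3ccc(OCc4ccccc4)cc3)O2)cc(OS(=O)(=O)c2ccc(C)cc2)c1OS(=O)(=O)c1ccc(C)cc1 | intermediate
11 | (2S,4R,6S)-2-{2-[4-(benzyloxy)phenyl]ethyl}-6-[3-methoxy-4,5-bis(tosyloxy)phenyl]oxan-4-ol (all-cis) | COc1cc([C@@H]2C[C@H](O)C[C@H](CCc3ccc(OCc4ccccc4)cc3)O2)cc(OS(=O)(=O)c2ccc(C)cc2)c1OS(=O)(=O)c1ccc(C)cc1 | intermediate
12 | (2S,4S,6S)-2-{2-[4-(benzyloxy)phenyl]ethyl}-6-[3-methoxy-4,5-bis(tosyloxy)phenyl]oxan-4-yl 4-nitrobenzoate | COc1cc([C@@H]2C[C@@H](OC(=O)c3ccc([N+](=O)[O-])cc3)C[C@H](CCc3ccc(OCc4ccccc4)cc3)O2)cc(OS(=O)(=O)c2ccc(C)cc2)c1OS(=O)(=O)c1ccc(C)cc1 | intermediate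
13 | (2S,4S,6S)-2-{2-[4-(benzyloxy)phenyl]ethyl}-6-(3,4-dihydroxy-5-methoxyphenyl)oxan-4-ol | COc1cc([C@@H]2C[C@@H](O)C[C@H](CCc3ccc(OCc4ccccc4)cc3)O2)cc(O)c1O | intermediate
14 | (3R,5S)-1-(3,4-dihydroxy-5-methoxyphenyl)-7-(4-hydroxyphenyl)heptane-3,5-diol | COc1cc(CC[C@@H](O)C[C@@H](O)CCc2ccc(O)cc2)cc(O)c1O | target

**Summary**

Total step count: 8. Longest linear sequence: 6 steps (1, 2, 5, 6, 7, 8) from 5-hydroxyvanillin.

**Steps most likely to fail**

Step 5. The risk is 2-oxonia-Cope side-chain exchange and benzylic ionisation at C1 competing with cyclisation, lowering enantiopurity and yield, together with partial acid cleavage of the benzyl ether. The fallback sets out from 5 and comes back at 11. Alcohol 5 would be esterified with commercial 3-[4-(benzyloxy)phenyl]propanoic acid (DCC, DMAP, CH2Cl2) to give the propanoate ester F1. Reductive acetylation (DIBAL-H, CH2Cl2, −78 °C; then Ac2O, pyridine, DMAP) would give the α-acetoxy ether F2. Ionisation of F2 with BF3·OEt2 and AcOH in hexane–CH2Cl2 at 0 °C (segment-coupling Prins cyclisation, with no free aldehyde or water and hence no hydrolytic exchange) would give the all-cis oxan-4-yl acetate F3, and K2CO3 in MeOH would then give 11.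

Step 7. The risk is incomplete hydrolytic cleavage of the second sulfonate, sulfonyl migration between the two catechol oxygens, or air oxidation of the catecholate at reflux. The fallback sets out from 12 and comes back at 13. Methanolysis of the ester alone (K2CO3, MeOH, rt) would give the axial alcohol bis-tosylate F4. Reductive S–O cleavage by electron transfer (Mg turnings, MeOH, rt; or sodium naphthalenide, THF, −78 °C) instead of hydrolysis would then give 13 under non-hydrolytic, near-neutral conditions.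

Step 8. The risk is that hydrogenolysis stalls after O-debenzylation, leaving the oxane C1–O bond intact, or that forcing conditions begin to reduce the arenes. The fallback sets out from 13 and comes back at 14. Neutral hydrogenation (H2, Pd/C, EtOAc–MeOH) would remove only the benzyl group and give the free-phenol oxane F5. Ionic hydrogenation (Et3SiH, TFA, CH2Cl2, 0 °C → rt, then brief K2CO3/MeOH to cleave any trifluoroacetates) would open the ring through the 4-hydroxybenzylic cation and hydride transfer from silicon to give 14.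

**Further compounds**

F1 | step 5 | (1S)-1-[3-methoxy-4,5-bis(tosyloxy)phenyl]but-3-en-1-yl 3-[4-(benzyloxy)phenyl]propanoate | COc1cc([C@@H](OC(=O)CCc2ccc(OCc3ccccc3)cc2)CC=C)cc(OS(=O)(=O)c2ccc(C)cc2)c1OS(=O)(=O)c1ccc(C)cc1
F2 | step 5 | 1-{(1S)-1-[3-methoxy-4,5-bis(tosyloxy)phenyl]but-3-en-1-yloxy}-3-[4-(benzyloxy)phenyl]propyl acetate (acetal epimers) | COc1cc([C@@H](OC(OC(C)=O)CCc2ccc(OCc3ccccc3)cc2)CC=C)cc(OS(=O)(=O)c2ccc(C)cc2)c1OS(=O)(=O)c1ccc(C)cc1
F3 | step 5 | (2S,4R,6S)-2-{2-[4-(benzyloxy)phenyl]ethyl}-6-[3-methoxy-4,5-bis(tosyloxy)phenyl]oxan-4-yl acetate | COc1cc([C@@H]2C[C@H](OC(C)=O)C[C@H](CCc3ccc(OCc4ccccc4)cc3)O2)cc(OS(=O)(=O)c2ccc(C)cc2)c1OS(=O)(=O)c1ccc(C)cc1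
F4 | step 7 | (2S,4S,6S)-2-{2-[4-(benzyloxy)phenyl]ethyl}-6-[3-methoxy-4,5-bis(tosyloxy)phenyl]oxan-4-ol | COc1cc([C@@H]2C[C@@H](O)C[C@H](CCc3ccc(OCc4ccccc4)cc3)O2)cc(OS(=O)(=O)c2ccc(C)cc2)c1OS(=O)(=O)c1ccc(C)cc1
F5 | step 8 | (2S,4S,6S)-2-(3,4-dihydroxy-5-methoxyphenyl)-6-[2-(4-hydroxyphenyl)ethyl]oxan-4-ol | COc1cc([C@@H]2C[C@@H](O)C[C@H](CCc3ccc(O)cc3)O2)cc(O)c1O
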